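D made in a flask cannot all remain D: it passes into J and back, D ⇌ J (K3 = 4.1, k3 = 3.9 × 10⁻⁴ /min, Ea3 = 103 kJ/mol, ΔH3 = −29.0 kJ/mol), towards a balance.

| flask | Q | G | X | temperature | time |
|---|---|---|---|---|---|
| red | 0.20 M | 1.00 M | 0.26 mM | 5 °C | 6.0 d |
| violet | 0.20 M | 1.00 M | 0.26 mM | −10 °C | 6.0 d |

    G + X → G.X (k1 = 41 /M/min, Ea1 = 43.0 kJ/mol)
    G.X ⇌ Z (K2 = 2.5, k2 = 59 /min, Ea2 = 62.0 kJ/mol, ΔH2 = −47.0 kJ/mol)
    D ⇌ J (K3 = 4.1, k3 = 3.9 × 10⁻⁴ /min, Ea3 = 103 kJ/mol, ΔH3 = −29.0 kJ/mol)
    Q.Z ⇌ X + D (K4 = 0.075 M, k4 = 6.2 /min, Ea4 = 80.0 kJ/mol, ΔH4 = 18.0 kJ/mol)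
    Q + Z ⇌ Q.Z (K5 = 10 /M, k5 = 4.6 /M/min, Ea5 = 37.0 kJ/mol, ΔH5 = −5.00 kJ/mol)
    (constants at 5 °C)

- the list of constants is for 5 °C, to be carried to other temperatures by the activation energies and enthalpies

1. which flask leads in amount of D, in percent of the Q charged ("all alike" within 1.5 percentage points) (red / violet / all alike)
2. how much D is there at the end, in percent of the Q charged: red
3. how much D is there at the end, in percent of the Q charged: violet

The catalyst X takes up G and passes through G.X to Z. Z binds Q, and Q.Z releases D and gives X back; J then comes from D. The decision for the next run is the bath, with charges and time unchanged: red's 5 °C or violet's −10 °C.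

Two numbers place each flask. The zero of the scale is s, the part of D in D plus J at balance, which is one over one plus K, where K is the equilibrium constant of D ⇌ J at the flask's temperature. Red's forward constant 3.9 × 10⁻⁴ /min and K of 4.1 give 4.19 for n, the relaxation number: forward plus backward rate constant of D ⇌ J, times the time.

This hand reckoning takes D, as a share of the Q charged, to be s plus the excess above s shrunk by exp(−n). It counts all Q as D from the start, so the time the cycle needs and any Q left over stand outside it. Violet's constants are carried from red's by the activation energy and the enthalpy.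

| flask | K | forward constant | s | n | D reckoned |
|---|---|---|---|---|---|
| red | 4.1 | 3.9 × 10⁻⁴ /min | 19.6% | 4.19 | 20.8% |
| violet | 8.38 | 3.08 × 10⁻⁵ /min | 10.7% | 0.298 | 77.0% |

Red's n is larger than violet's, so the reckoning puts red close to its s, under thermodynamic control, and violet under kinetic control. The reckoning puts the lead with violet, and so the next run goes into the cold bath.

The forecast also names violet, with 22.7% for red and 78% for violet. Of red it says “D relaxes nearly to equilibrium”. Its grounds are a steady-state flux through the cycle and the relaxation of D towards J. Its figures lie above the hand reckoning in red and in violet.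

The simulation gives 22.7% of D for red and 77.9% for violet, so violet leads. Red's D and J have a relaxation half-life of 0.992 d, short against the time, and red, at n = 4.19, ends with 77.2% as J; violet, at n = 0.298, ends with 15.0% as J and 7.0% as unbound Q. Red's recipe run at 20 °C has n = 48.2 and s = 31.7%, and that flask ends with 31.7% of D.

(The rate constants are invented.)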